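Leoligin is cut at O1–C2, C2–C3 and C4–C7'. The chain C9–C3–C4–C5 of the tetrahydrofuran (ring O1–C2–C3–C4–C5; C9 is the ester-bearing carbon on C3) is treated as the γ, β, α and carbonyl carbons of a butyrolactone. One three-component operation joins a lithiated veratraldehyde dithiane (C2), the (R)-γ-(silyloxymethyl)butenolide made from D-glutamic acid, and veratryl bromide (C7'), forming C2–C3 and C4–C7' and both ring stereocentres as an all-trans lactone. Because leoligin's ring closes through C2 where the lactone closed through C9, that trans pair emerges as the 3,4-cis pair after reduction, excision of the spare glutamate carbon and cation closure of O1–C2; angeloylation follows.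

Key step: step 7

Remark on the chemistry: D-glutamic acid (R) is the correct antipode, because diazotisation proceeds with retention and the anti,anti adduct of the (R)-butenolide maps onto (2S,3R,4R). The silyl group is taken as tert-butyldiphenylsilyl, which is bulkier and more robust than a trialkylsilyl group. The one-carbon excision is placed before the ether closure, so that only the C5 hydroxyl can form a five-membered ring with the C2 cation. Open-chain intermediates are discussed with the atom numbers of the target (O1, C2–C5, C9, C7'; C10 is the carbon that is later cut off).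

Step 1
Reactants: 1 D-glutamic acid
Product: 2 (R)-5-oxotetrahydrofuran-2-carboxylic acid
Conditions: NaNO2, aq. HCl, 0 °C → rt
Reagents that add atoms: none
Why: Nitrous acid deamination of the α-amino acid should proceed with net retention (double inversion through an α-lactone opened by the γ-carboxyl group), so the (R) centre of 1 is carried into lactone acid 2.

Step 2
Reactants: 2 (R)-5-oxotetrahydrofuran-2-carboxylic acid
Product: 3 (R)-5-(hydroxymethyl)dihydrofuran-2(3H)-one
Conditions: BH3·SMe2, THF, 0 °C → rt; MeOH quench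
Reagents that add atoms: none
Why: Borane reduces a carboxylic acid chemoselectively in the presence of a lactone and does not touch the stereocentre.

Step 3
Reactants: 3 (R)-5-(hydroxymethyl)dihydrofuran-2(3H)-one
Product: 4 (R)-5-[(tert-butyldiphenylsilyloxy)methyl]dihydrofuran-2(3H)-one
Conditions: TBDPSCl, imidazole, DMF, 0 °C → rt
Reagents that add atoms: tert-butyl(chloro)diphenylsilane, CC(C)(C)[Si](Cl)(c1ccccc1)c1ccccc1
Why: Standard silyl ether formation on a primary alcohol, with a bulky group chosen to shield one face of the later butenolide and to survive organolithium, divalent mercury and hydride reagents.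

Step 4
Reactants: 4 (R)-5-[(tert-butyldiphenylsilyloxy)methyl]dihydrofuran-2(3H)-one
Product: 5 (5R)-5-[(tert-butyldiphenylsilyloxy)methyl]-3-(phenylselanyl)dihydrofuran-2(3H)-one (mixture of C3 epimers)
Conditions: LiN(i-Pr)2, THF, −78 °C; enolate added to PhSeBr, −78 °C
Reagents that add atoms: phenylselenyl bromide, Br[Se]c1ccccc1
Why: α-Selenenylation of the lithium lactone enolate is a standard reaction, and the configuration of the new selenium-bearing carbon is irrelevant because that centre becomes sp2 in step 5.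

Step 5
Reactants: 5 (5R)-5-[(tert-butyldiphenylsilyloxy)methyl]-3-(phenylselanyl)dihydrofuran-2(3H)-one
Product: 7 (R)-5-[(tert-butyldiphenylsilyloxy)methyl]furan-2(5H)-one, via α-phenylseleninyl lactone 6 (not isolated)
Conditions: 30% H2O2, pyridine, CH2Cl2, 0 °C → rt
Reagents that add atoms: none
Why: Oxidation to the selenoxide is followed by spontaneous syn-elimination (selenoxide elimination) toward the only β-hydrogens, which should give the conjugated butenolide with the γ stereocentre untouched.

Step 6
Reactants: 8 3,4-dimethoxybenzaldehyde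
Product: 9 2-(3,4-dimethoxyphenyl)-1,3-dithiane
Conditions: HS(CH2)3SH, BF3·OEt2 (cat.), CH2Cl2, 0 °C → rt
Reagents that add atoms: propane-1,3-dithiol, SCCCS
Why: Lewis-acid-catalysed dithioacetalisation of an aromatic aldehyde is routine and installs the acyl-anion equivalent for C2.

Step 7
Reactants: 9 2-(3,4-dimethoxyphenyl)-1,3-dithiane; 7 (R)-5-[(tert-butyldiphenylsilyloxy)methyl]furan-2(5H)-one; 10 4-(bromomethyl)-1,2-dimethoxybenzene
Product: 13 (3R,4R,5R)-5-[(tert-butyldiphenylsilyloxy)methyl]-3-(3,4-dimethoxybenzyl)-4-[2-(3,4-dimethoxyphenyl)-1,3-dithian-2-yl]dihydrofuran-2(3H)-one, via 2-lithio-2-(3,4-dimethoxyphenyl)-1,3-dithiane 11 (not isolated), via lithium enolate of the trans β-adduct 12 (not isolated)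
Conditions: n-BuLi, THF, −78 °C; 7, −78 °C; then 10, DMPU, −78 → −20 °C
Reagents that add atoms: none
Why: The aryl-stabilised dithiane anion 11 adds in a Michael sense to the β-carbon of butenolide 7, and the lithium enolate 12 formed is C-alkylated by benzylic bromide 10 once DMPU is added. The closest known reaction type is the tandem conjugate addition–enolate alkylation of butenolides with lithiated aryl dithianes, as used for dibenzylbutyrolactone lignans. No ring is closed. The lactone β-carbon (C3 of the target) is set by the γ-silyloxymethyl group, which blocks its own face so that the nucleophile enters anti; the lactone α-carbon (C4 of the target) is set by the new dithianyl group, which sends the electrophile to the opposite face, so the all-trans lactone should result. The step needs 1,4- over 1,2-addition, secured by the soft, hindered dithiane anion, and facial selectivity in both bond formations, secured by the γ → β → α relay on the nearly flat five-membered ring.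

Step 8
Reactants: 13 (3R,4R,5R)-5-[(tert-butyldiphenylsilyloxy)methyl]-3-(3,4-dimethoxybenzyl)-4-[2-(3,4-dimethoxyphenyl)-1,3-dithian-2-yl]dihydrofuran-2(3H)-one
Product: 14 (3R,4R,5R)-5-[(tert-butyldiphenylsilyloxy)methyl]-3-(3,4-dimethoxybenzyl)-4-(3,4-dimethoxybenzoyl)dihydrofuran-2(3H)-one
Conditions: Hg(ClO4)2, CaCO3, THF/H2O, 0 °C → rt
Reagents that add atoms: water, O
Why: Thiophilic, divalent-mercury-assisted hydrolysis of the S,S-acetal is buffered by CaCO3 so that silyl ether and lactone survive, and the carbon α to the new ketone already sits in the thermodynamically preferred all-trans arrangement.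

Step 9
Reactants: 14 (3R,4R,5R)-5-[(tert-butyldiphenylsilyloxy)methyl]-3-(3,4-dimethoxybenzyl)-4-(3,4-dimethoxybenzoyl)dihydrofuran-2(3H)-one
Product: 15 (2R,3S,4R)-5-(tert-butyldiphenylsilyloxy)-2-(3,4-dimethoxybenzyl)-3-[(3,4-dimethoxyphenyl)(hydroxy)methyl]pentane-1,4-diol (mixture of epimers at the benzylic carbinol)
Conditions: LiAlH4, THF, 0 °C → rt; aqueous work-up
Reagents that add atoms: none
Why: Exhaustive hydride reduction converts the lactone into the C9/C5 diol and the aryl ketone into the C2 carbinol, whose configuration is of no consequence because C2 is ionised in step 12.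

Step 10
Reactants: 15 (2R,3S,4R)-5-(tert-butyldiphenylsilyloxy)-2-(3,4-dimethoxybenzyl)-3-[(3,4-dimethoxyphenyl)(hydroxy)methyl]pentane-1,4-diol
Product: 16 (2R,3S,4R)-4-(3,4-dimethoxybenzyl)-3-[(3,4-dimethoxyphenyl)(hydroxy)methyl]pentane-1,2,5-triol (mixture of epimers at the benzylic carbinol)
Conditions: Bu4NF, THF, rt
Reagents that add atoms: none
Why: Fluoride-mediated desilylation frees the C10 hydroxyl and so exposes the only vicinal diol of the molecule (C9/C10).

Step 11
Reactants: 16 (2R,3S,4R)-4-(3,4-dimethoxybenzyl)-3-[(3,4-dimethoxyphenyl)(hydroxy)methyl]pentane-1,2,5-triol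
Product: 18 (2R,3R)-2-(3,4-dimethoxybenzyl)-3-[(3,4-dimethoxyphenyl)(hydroxy)methyl]butane-1,4-diol (mixture of epimers at the benzylic carbinol), via hydroxy aldehyde 17 (not isolated)
Conditions: NaIO4, THF/H2O, 0 °C; extractive work-up; then NaBH4, MeOH, 0 °C
Reagents that add atoms: none
Why: Malaprade glycol cleavage removes C10, the carbon that came from the glutamate α-carboxyl group, and the aldehyde, which should rest as its lactol with the C5 hydroxyl and so resist epimerisation at C3, is reduced at once to the C9 primary alcohol.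

Step 12
Reactants: 18 (2R,3R)-2-(3,4-dimethoxybenzyl)-3-[(3,4-dimethoxyphenyl)(hydroxy)methyl]butane-1,4-diol
Product: 19 [(2S,3R,4R)-4-(3,4-dimethoxybenzyl)-2-(3,4-dimethoxyphenyl)tetrahydrofuran-3-yl]methanol
Conditions: (+)-camphor-10-sulfonic acid (cat.), CH2Cl2, 0 °C → rt
Reagents that add atoms: none
Why: Acid-catalysed cyclodehydration ionises the electron-rich benzylic alcohol and the C5 hydroxyl captures the cation to form O1–C2 (the C9 hydroxyl could only give an oxetane), and this reversible closure should place the aryl group trans to the C3 hydroxymethyl group, setting C2 as S.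

Step 13
Reactants: 19 [(2S,3R,4R)-4-(3,4-dimethoxybenzyl)-2-(3,4-dimethoxyphenyl)tetrahydrofuran-3-yl]methanol; 20 angelic acid
Product: 21 leoligin, [(2S,3R,4R)-4-(3,4-dimethoxybenzyl)-2-(3,4-dimethoxyphenyl)tetrahydrofuran-3-yl]methyl (2Z)-2-methylbut-2-enoate
Conditions: PPh3, DIAD, THF, 0 °C → rt
Reagents that add atoms: none
Why: The Mitsunobu esterification activates the primary alcohol and not the acid, so no acylating angeloyl species is formed and the Z double bond should not isomerise to the tiglate; no stereocentre is involved.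

Compound list
1 | D-glutamic acid, (R)-2-aminopentanedioic acid | N[C@H](CCC(=O)O)C(=O)O | starting material
2 | (R)-5-oxotetrahydrofuran-2-carboxylic acid | O1[C@@H](C(=O)O)CCC1=O | intermediate
3 | (R)-5-(hydroxymethyl)dihydrofuran-2(3H)-one | O1[C@@H](CO)CCC1=O | intermediate
4 | (R)-5-[(tert-butyldiphenylsilyloxy)methyl]dihydrofuran-2(3H)-one | O1[C@@H](CO[Si](c2ccccc2)(c2ccccc2)C(C)(C)C)CCC1=O | intermediate
5 | (5R)-5-[(tert-butyldiphenylsilyloxy)methyl]-3-(phenylselanyl)dihydrofuran-2(3H)-one, C3 epimers | O1[C@@H](CO[Si](c2ccccc2)(c2ccccc2)C(C)(C)C)CC([Se]c2ccccc2)C1=O | intermediate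
6 | (5R)-5-[(tert-butyldiphenylsilyloxy)methyl]-3-(phenylseleninyl)dihydrofuran-2(3H)-one | O1[C@@H](CO[Si](c2ccccc2)(c2ccccc2)C(C)(C)C)CC([Se](=O)c2ccccc2)C1=O | intermediate
7 | (R)-5-[(tert-butyldiphenylsilyloxy)methyl]furan-2(5H)-one | O1[C@@H](CO[Si](c2ccccc2)(c2ccccc2)C(C)(C)C)C=CC1=O | intermediate
8 | 3,4-dimethoxybenzaldehyde | COc1ccc(C=O)cc1OC | starting material
9 | 2-(3,4-dimethoxyphenyl)-1,3-dithiane | COc1ccc(C2SCCCS2)cc1OC | intermediate
10 | 4-(bromomethyl)-1,2-dimethoxybenzene | COc1ccc(CBr)cc1OC | starting material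
11 | 2-lithio-2-(3,4-dimethoxyphenyl)-1,3-dithiane | [Li]C1(c2ccc(OC)c(OC)c2)SCCCS1 | intermediate
12 | lithium enolate of (4R,5R)-5-[(tert-butyldiphenylsilyloxy)methyl]-4-[2-(3,4-dimethoxyphenyl)-1,3-dithian-2-yl]dihydrofuran-2(3H)-one | O1[C@@H](CO[Si](c2ccccc2)(c2ccccc2)C(C)(C)C)[C@H](C2(c3ccc(OC)c(OC)c3)SCCCS2)C=C1O[Li] | intermediate
13 | (3R,4R,5R)-5-[(tert-butyldiphenylsilyloxy)methyl]-3-(3,4-dimethoxybenzyl)-4-[2-(3,4-dimethoxyphenyl)-1,3-dithian-2-yl]dihydrofuran-2(3H)-one | O1[C@@H](CO[Si](c2ccccc2)(c2ccccc2)C(C)(C)C)[C@H](C2(c3ccc(OC)c(OC)c3)SCCCS2)[C@@H](Cc2ccc(OC)c(OC)c2)C1=O | intermediate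
14 | (3R,4R,5R)-5-[(tert-butyldiphenylsilyloxy)methyl]-3-(3,4-dimethoxybenzyl)-4-(3,4-dimethoxybenzoyl)dihydrofuran-2(3H)-one | O1[C@@H](CO[Si](c2ccccc2)(c2ccccc2)C(C)(C)C)[C@H](C(=O)c2ccc(OC)c(OC)c2)[C@@H](Cc2ccc(OC)c(OC)c2)C1=O | intermediate
15 | (2R,3S,4R)-5-(tert-butyldiphenylsilyloxy)-2-(3,4-dimethoxybenzyl)-3-[(3,4-dimethoxyphenyl)(hydroxy)methyl]pentane-1,4-diol, carbinol epimers | O[C@@H](CO[Si](c1ccccc1)(c1ccccc1)C(C)(C)C)[C@H](C(O)c1ccc(OC)c(OC)c1)[C@@H](Cc1ccc(OC)c(OC)c1)CO | intermediate
16 | (2R,3S,4R)-4-(3,4-dimethoxybenzyl)-3-[(3,4-dimethoxyphenyl)(hydroxy)methyl]pentane-1,2,5-triol, carbinol epimers | O[C@@H](CO)[C@H](C(O)c1ccc(OC)c(OC)c1)[C@@H](Cc1ccc(OC)c(OC)c1)CO | intermediate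
17 | (2S,3R)-3-(3,4-dimethoxybenzyl)-2-[(3,4-dimethoxyphenyl)(hydroxy)methyl]-4-hydroxybutanal, carbinol epimers, in equilibrium with its lactol | O=C[C@H](C(O)c1ccc(OC)c(OC)c1)[C@@H](Cc1ccc(OC)c(OC)c1)CO | intermediate
18 | (2R,3R)-2-(3,4-dimethoxybenzyl)-3-[(3,4-dimethoxyphenyl)(hydroxy)methyl]butane-1,4-diol, carbinol epimers | OC[C@H](C(O)c1ccc(OC)c(OC)c1)[C@@H](Cc1ccc(OC)c(OC)c1)CO | intermediate
19 | [(2S,3R,4R)-4-(3,4-dimethoxybenzyl)-2-(3,4-dimethoxyphenyl)tetrahydrofuran-3-yl]methanol | OC[C@H]1[C@@H](Cc2ccc(OC)c(OC)c2)CO[C@@H]1c1ccc(OC)c(OC)c1 | intermediate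
20 | angelic acid, (Z)-2-methylbut-2-enoic acid | C/C=C(/C)C(=O)O | starting material
21 | leoligin, [(2S,3R,4R)-4-(3,4-dimethoxybenzyl)-2-(3,4-dimethoxyphenyl)tetrahydrofuran-3-yl]methyl (2Z)-2-methylbut-2-enoate | C/C=C(/C)C(=O)OC[C@H]1[C@@H](Cc2ccc(OC)c(OC)c2)CO[C@@H]1c1ccc(OC)c(OC)c1 | target

Total step count: 13. Longest linear sequence: 12 steps (steps 1–5 and 7–13, from D-glutamic acid); the dithiane branch (step 6) is one step. Lactone alcohol 3 is itself believed to be an article of commerce, and entering there would remove steps 1 and 2.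

Steps most likely to fail

Step 7. The lithium enolate 12 may be protonated before it is alkylated (by the dithiane C–H or the γ-hydrogen of unreacted butenolide), or C-benzylation next to the bulky dithianyl group may be slow, so that the two-component adduct accumulates. Facial control in the alkylation may also erode if the mixture has to be warmed. The fallback uncouples the two bond formations and sets out from 7 and 9. The conjugate addition alone (n-BuLi, THF, −78 °C) is quenched with NH4Cl to give (4R,5R)-5-[(tert-butyldiphenylsilyloxy)methyl]-4-[2-(3,4-dimethoxyphenyl)-1,3-dithian-2-yl]dihydrofuran-2(3H)-one F1, which is purified. F1 is then deprotonated on its own with KN(SiMe3)2 in THF/DMPU at −78 °C and alkylated with 10 anti to the dithianyl group, which returns to the route at 13. The separate enolisation allows a more reactive potassium enolate and a clean stoichiometry for the bromide.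

Step 12. The benzylic cation may be captured by the electron-rich veratryl ring on C7' (six-membered Friedel–Crafts closure to an aryltetralin), or the hydroxyl may close from the wrong face and give the 2,3-cis ether. The fallback closes the ring one stage earlier and sets out from 15, whose C3 substituent is the much bulkier CH(OH)CH2OSi group and which has no second primary hydroxyl. Catalytic camphorsulfonic acid in CH2Cl2 at −20 → 0 °C should give (1R)-2-(tert-butyldiphenylsilyloxy)-1-[(2S,3R,4R)-4-(3,4-dimethoxybenzyl)-2-(3,4-dimethoxyphenyl)tetrahydrofuran-3-yl]ethanol F2, with a stronger steric preference for the 2,3-trans ether and a faster closure at lower temperature. Bu4NF in THF then gives (1R)-1-[(2S,3R,4R)-4-(3,4-dimethoxybenzyl)-2-(3,4-dimethoxyphenyl)tetrahydrofuran-3-yl]ethane-1,2-diol F3. NaIO4 in THF/H2O cleaves F3 to (2S,3S,4R)-4-(3,4-dimethoxybenzyl)-2-(3,4-dimethoxyphenyl)tetrahydrofuran-3-carbaldehyde F4, which is reduced without delay with NaBH4 in MeOH at 0 °C, returning to the route at 19.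

Step 13. The angelate may isomerise to the thermodynamically preferred tiglate during esterification, or the betaine may be consumed unproductively with the β-branched alcohol. The fallback reverses the roles of the partners and sets out from 19. MsCl and Et3N in CH2Cl2 at 0 °C give [(2S,3R,4R)-4-(3,4-dimethoxybenzyl)-2-(3,4-dimethoxyphenyl)tetrahydrofuran-3-yl]methyl methanesulfonate F5. F5 is displaced by the caesium carboxylate made from angelic acid 20 and Cs2CO3 in DMF at 40–50 °C, an O-alkylation in which the acid is never activated at its carbonyl group, and this returns to the route at 21.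

Further compounds
F1 | step 7 | (4R,5R)-5-[(tert-butyldiphenylsilyloxy)methyl]-4-[2-(3,4-dimethoxyphenyl)-1,3-dithian-2-yl]dihydrofuran-2(3H)-one | O1[C@@H](CO[Si](c2ccccc2)(c2ccccc2)C(C)(C)C)[C@H](C2(c3ccc(OC)c(OC)c3)SCCCS2)CC1=O
F2 | step 12 | (1R)-2-(tert-butyldiphenylsilyloxy)-1-[(2S,3R,4R)-4-(3,4-dimethoxybenzyl)-2-(3,4-dimethoxyphenyl)tetrahydrofuran-3-yl]ethanol | O[C@@H](CO[Si](c1ccccc1)(c1ccccc1)C(C)(C)C)[C@H]1[C@@H](Cc2ccc(OC)c(OC)c2)CO[C@@H]1c1ccc(OC)c(OC)c1
F3 | step 12 | (1R)-1-[(2S,3R,4R)-4-(3,4-dimethoxybenzyl)-2-(3,4-dimethoxyphenyl)tetrahydrofuran-3-yl]ethane-1,2-diol | O[C@@H](CO)[C@H]1[C@@H](Cc2ccc(OC)c(OC)c2)CO[C@@H]1c1ccc(OC)c(OC)c1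
F4 | step 12 | (2S,3S,4R)-4-(3,4-dimethoxybenzyl)-2-(3,4-dimethoxyphenyl)tetrahydrofuran-3-carbaldehyde | O=C[C@H]1[C@@H](Cc2ccc(OC)c(OC)c2)CO[C@@H]1c1ccc(OC)c(OC)c1
F5 | step 13 | [(2S,3R,4R)-4-(3,4-dimethoxybenzyl)-2-(3,4-dimethoxyphenyl)tetrahydrofuran-3-yl]methyl methanesulfonate | CS(=O)(=O)OC[C@H]1[C@@H](Cc2ccc(OC)c(OC)c2)CO[C@@H]1c1ccc(OC)c(OC)c1
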